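**Retrosynthetic overview**
- Hansforester J (25) ⇐ silyl ether 24 ⇐ tetraacetate 23 ⇐ bis(α-methyl ketone) 22 by a twofold Baeyer–Villiger oxygen insertion. The plan rests on the two ester oxygens bound to C2 of the 1-arylpropan-2-yl units: a CH(CH3) carbon next to the ArCH2 group of ring A (3,5-dihydroxyphenyl) and of ring C (the 2,4-dihydroxybenzoate ring). This is the carbon that migrates from an α-methyl ketone.
- 22 ⇐ central aroyl ester bond (ring C acid 18 + alcohol 9, retention at the carbinol), followed by benzyl-to-acetate exchange on the four phenols.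
- 9 and 18 ⇐ one Weinreb amide 5 (auxiliary-controlled benzylation of 1 with 2): methyl ketone, then (+)-Ipc2BCl aldol with acetaldehyde 7. The ring C carboxyl comes from Vilsmeier–Haack formylation of 5 and Pinnick oxidation.
- No ring is formed at any stage; both benzene rings come from 2.

Key step: step 15

Assumption: (+)-Ipc2BCl (from (−)-α-pinene) is taken to be the antipode whose methyl ketone enolates add to the Si face of acetaldehyde, which corresponds to the (R)-carbinol; the enantiomeric reagent would be used if the sense proved opposite.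

Step 1
Reactants: 1 (S)-4-benzyl-3-propionyloxazolidin-2-one; 2 3,5-bis(benzyloxy)benzyl bromide
Product: 4 (S)-4-benzyl-3-[(R)-3-(3,5-bis(benzyloxy)phenyl)-2-methylpropanoyl]oxazolidin-2-one, via sodium Z-enolate 3 (not isolated)
Conditions: NaN(SiMe3)2, THF, −78 °C; then 2, −78 → −30 °C
Reagents that add atoms: none
Why: Evans asymmetric alkylation, in which the chelated sodium Z-enolate is benzylated on the face opposite the C4 benzyl group of the auxiliary, which sets the (R)-α-methyl centre.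

Step 2
Reactants: 4 (S)-4-benzyl-3-[(R)-3-(3,5-bis(benzyloxy)phenyl)-2-methylpropanoyl]oxazolidin-2-one
Product: 5 (R)-3-[3,5-bis(benzyloxy)phenyl]-N-methoxy-N,2-dimethylpropanamide
Conditions: MeNH(OMe)·HCl, AlMe3, CH2Cl2, −15 °C → rt; aq. KNaC4H4O6 (potassium sodium tartrate) work-up
Reagents that add atoms: N,O-dimethylhydroxylamine hydrochloride, CNOC.Cl
Why: Aluminium amide transamination (Weinreb amide formation) should cleave the exocyclic imide carbonyl under Lewis-acidic, non-enolising conditions, so the α-centre is kept and the auxiliary is released.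

Step 3
Reactants: 5 (R)-3-[3,5-bis(benzyloxy)phenyl]-N-methoxy-N,2-dimethylpropanamide
Product: 6 (R)-4-[3,5-bis(benzyloxy)phenyl]-3-methylbutan-2-one
Conditions: MeMgBr, THF, 0 °C; aq. NH4Cl
Reagents that add atoms: methylmagnesium bromide, C[Mg]Br
Why: Weinreb ketone synthesis, in which the Grignard adduct is held as a magnesium chelate until quench, so one methyl group is delivered and the α-centre is not enolised.

Step 4
Reactants: 6 (R)-4-[3,5-bis(benzyloxy)phenyl]-3-methylbutan-2-one; 7 acetaldehyde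
Product: 9 (2R,5R)-1-[3,5-bis(benzyloxy)phenyl]-5-hydroxy-2-methylhexan-3-one, via diisopinocampheylboron enolate 8 (not isolated)
Conditions: (+)-Ipc2BCl, Et3N, Et2O, 0 °C; then 7, −78 → −20 °C; then MeOH, pH 7 buffer, H2O2, 0 °C
Reagents that add atoms: none
Why: Diisopinocampheylboron-mediated methyl ketone aldol, in which kinetic enolisation occurs on the methyl side only (the α-methine centre is untouched) and the chiral boron ligands direct the enolate to the Si face of acetaldehyde to set the (5R)-carbinol, any C5 epimer being a diastereomer that should be removable by chromatography.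

Step 5
Reactants: 5 (R)-3-[3,5-bis(benzyloxy)phenyl]-N-methoxy-N,2-dimethylpropanamide
Product: 11 (R)-3-[3,5-bis(benzyloxy)-2-formylphenyl]-N-methoxy-N,2-dimethylpropanamide, via aryl iminium chloride 10 (not isolated)
Conditions: POCl3, DMF, 0 → 40 °C; then aq. NaOAc
Reagents that add atoms: N,N-dimethylformamide, CN(C)C=O; water, O
Why: Vilsmeier–Haack formylation, in which the chloroiminium ion should attack the resorcinol diether ring ortho to the alkyl chain and para to one benzyloxy group (the position between the two ethers is more hindered), while the Weinreb amide is inert to the reagent.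

Step 6
Reactants: 11 (R)-3-[3,5-bis(benzyloxy)-2-formylphenyl]-N-methoxy-N,2-dimethylpropanamide
Product: 12 2,4-bis(benzyloxy)-6-[(R)-3-[methoxy(methyl)amino]-2-methyl-3-oxopropyl]benzoic acid
Conditions: NaClO2, NaH2PO4, 2-methyl-2-butene, t-BuOH/H2O, 0 °C → rt
Reagents that add atoms: sodium chlorite, [Na+].[O-]Cl=O
Why: Pinnick oxidation should convert the hindered aryl aldehyde into the acid under buffered conditions, with 2-methyl-2-butene trapping hypochlorous acid so that the electron-rich ring is not chlorinated.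

Step 7
Reactants: 12 2,4-bis(benzyloxy)-6-[(R)-3-[methoxy(methyl)amino]-2-methyl-3-oxopropyl]benzoic acid
Product: 13 allyl 2,4-bis(benzyloxy)-6-[(R)-3-[methoxy(methyl)amino]-2-methyl-3-oxopropyl]benzoate
Conditions: allyl bromide, K2CO3, DMF, rt
Reagents that add atoms: allyl bromide, C=CCBr
Why: SN2 O-alkylation of the carboxylate under mild carbonate base should give an ester that can later be removed under neutral conditions without touching the benzyl ethers.

Step 8
Reactants: 13 allyl 2,4-bis(benzyloxy)-6-[(R)-3-[methoxy(methyl)amino]-2-methyl-3-oxopropyl]benzoate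
Product: 14 allyl 2,4-bis(benzyloxy)-6-[(R)-2-methyl-3-oxobutyl]benzoate
Conditions: MeMgBr, THF, −10 → 0 °C; aq. NH4Cl
Reagents that add atoms: methylmagnesium bromide, C[Mg]Br
Why: Weinreb ketone synthesis, in which the Weinreb amide should react in preference to the di-ortho-substituted and therefore shielded allyl benzoate, and the chelated adduct protects the α-centre until quench.

Step 9
Reactants: 14 allyl 2,4-bis(benzyloxy)-6-[(R)-2-methyl-3-oxobutyl]benzoate; 7 acetaldehyde
Product: 16 allyl 2,4-bis(benzyloxy)-6-[(2R,5R)-5-hydroxy-2-methyl-3-oxohexyl]benzoate, via diisopinocampheylboron enolate 15 (not isolated)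
Conditions: (+)-Ipc2BCl, Et3N, Et2O, 0 °C; then 7, −78 → −20 °C; then MeOH, pH 7 buffer, H2O2, 0 °C
Reagents that add atoms: none
Why: The same diisopinocampheylboron-mediated methyl ketone aldol as in step 4, with methyl-side enolisation and reagent-controlled Si-face addition to acetaldehyde setting the (5R)-carbinol, the hindered ester being a spectator.

Step 10
Reactants: 16 allyl 2,4-bis(benzyloxy)-6-[(2R,5R)-5-hydroxy-2-methyl-3-oxohexyl]benzoate
Product: 17 allyl 2,4-bis(benzyloxy)-6-[(2R,5R)-5-(tert-butyldimethylsilyloxy)-2-methyl-3-oxohexyl]benzoate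
Conditions: TBSCl, imidazole, DMF, rt
Reagents that add atoms: tert-butyldimethylsilyl chloride, CC(C)(C)[Si](C)(C)Cl
Why: Imidazole-promoted silylation of the unhindered secondary alcohol is mild enough to avoid retro-aldol cleavage or β-elimination of the aldol.

Step 11
Reactants: 17 allyl 2,4-bis(benzyloxy)-6-[(2R,5R)-5-(tert-butyldimethylsilyloxy)-2-methyl-3-oxohexyl]benzoate
Product: 18 2,4-bis(benzyloxy)-6-[(2R,5R)-5-(tert-butyldimethylsilyloxy)-2-methyl-3-oxohexyl]benzoic acid
Conditions: Pd(PPh3)4 (cat.), morpholine, THF, rt; pH 4 buffer work-up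
Reagents that add atoms: none
Why: Tsuji–Trost deallylation, in which zerovalent palladium ionises the allyl ester to a π-allyl complex that morpholine traps, under near-neutral conditions that spare the benzyl ethers, the silyl ether and the β-silyloxy ketone.

Step 12
Reactants: 18 2,4-bis(benzyloxy)-6-[(2R,5R)-5-(tert-butyldimethylsilyloxy)-2-methyl-3-oxohexyl]benzoic acid; 9 (2R,5R)-1-[3,5-bis(benzyloxy)phenyl]-5-hydroxy-2-methylhexan-3-one
Product: 20 (2R,5R)-6-[3,5-bis(benzyloxy)phenyl]-5-methyl-4-oxohexan-2-yl 2,4-bis(benzyloxy)-6-[(2R,5R)-5-(tert-butyldimethylsilyloxy)-2-methyl-3-oxohexyl]benzoate, via acid chloride 19 (not isolated)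
Conditions: 1-chloro-N,N,2-trimethylprop-1-en-1-amine, CH2Cl2, 0 °C → rt; then 9, pyridine, DMAP, CH2Cl2, 0 °C → rt
Reagents that add atoms: none
Why: Acyl chloride esterification with nucleophilic catalysis by DMAP, in which the α-chloroenamine forms the aroyl chloride under neutral conditions that spare the silyl ether, the alcohol oxygen is acylated so the carbinol keeps its (R) configuration, and pyridine as the only base limits β-elimination of the β-acyloxy ketone.

Step 13
Reactants: 20 (2R,5R)-6-[3,5-bis(benzyloxy)phenyl]-5-methyl-4-oxohexan-2-yl 2,4-bis(benzyloxy)-6-[(2R,5R)-5-(tert-butyldimethylsilyloxy)-2-methyl-3-oxohexyl]benzoate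
Product: 21 (2R,5R)-6-(3,5-dihydroxyphenyl)-5-methyl-4-oxohexan-2-yl 6-[(2R,5R)-5-(tert-butyldimethylsilyloxy)-2-methyl-3-oxohexyl]-2,4-dihydroxybenzoate
Conditions: H2 (1 atm), Pd/C, EtOAc, rt
Reagents that add atoms: none
Why: Catalytic hydrogenolysis should cleave the four benzyl aryl ethers, while the ketones, the silyl ether and the ester (a homobenzylic, not benzylic, C–O bond) are not reduced.

Step 14
Reactants: 21 (2R,5R)-6-(3,5-dihydroxyphenyl)-5-methyl-4-oxohexan-2-yl 6-[(2R,5R)-5-(tert-butyldimethylsilyloxy)-2-methyl-3-oxohexyl]-2,4-dihydroxybenzoate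
Product: 22 (2R,5R)-6-(3,5-diacetoxyphenyl)-5-methyl-4-oxohexan-2-yl 2,4-diacetoxy-6-[(2R,5R)-5-(tert-butyldimethylsilyloxy)-2-methyl-3-oxohexyl]benzoate
Conditions: Ac2O, pyridine, DMAP (cat.), CH2Cl2, 0 °C → rt
Reagents that add atoms: acetic anhydride, CC(=O)OC(C)=O
Why: DMAP-catalysed acetylation of the four phenols (including the hydrogen-bonded ortho one) should turn both electron-rich rings into deactivated aryl acetates before the peracid step, the silyl ether blocking the only alcohol.

Step 15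
Reactants: 22 (2R,5R)-6-(3,5-diacetoxyphenyl)-5-methyl-4-oxohexan-2-yl 2,4-diacetoxy-6-[(2R,5R)-5-(tert-butyldimethylsilyloxy)-2-methyl-3-oxohexyl]benzoate
Product: 23 (R)-1-(3,5-diacetoxyphenyl)propan-2-yl (R)-3-{[2,4-diacetoxy-6-((R)-2-{[(R)-3-(tert-butyldimethylsilyloxy)butanoyl]oxy}propyl)benzoyl]oxy}butanoate (tetra-O-acetyl O-TBS Hansforester J)
Conditions: (CF3CO)2O, urea·H2O2, Na2HPO4, CH2Cl2, 0 °C → rt
Reagents that add atoms: trifluoroperacetic acid (generated from trifluoroacetic anhydride and urea–hydrogen peroxide), OOC(=O)C(F)(F)F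
Why: Baeyer–Villiger oxidation, in which trifluoroperacetic acid adds to each ketone carbonyl to give a Criegee adduct and the group antiperiplanar to the breaking O–O bond shifts from carbon to oxygen in a concerted 1,2-migration. The closest known reaction type is the peracid oxidation of acyclic α-branched (sec-alkyl) ketones to sec-alkyl esters, here run twice in one substrate. No ring is closed and no stereocentre is created; the two migrating CH(CH3)CH2Ar carbons keep their (R) configuration because the shift occurs with retention. The step needs secondary-over-primary migration at both ketones, and the substrate secures it because the competing CH2 groups are primary and carry an inductively withdrawing β-oxygen (aroyloxy on one ketone, silyloxy on the other). The Na2HPO4 buffer should prevent enolisation of the α-methyl centres, β-elimination and silyl ether cleavage, and the four aryl acetates deactivate rings A and C towards electrophilic hydroxylation by the peracid.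

Step 16
Reactants: 23 tetra-O-acetyl O-TBS Hansforester J
Product: 24 (R)-1-(3,5-dihydroxyphenyl)propan-2-yl (R)-3-{[6-((R)-2-{[(R)-3-(tert-butyldimethylsilyloxy)butanoyl]oxy}propyl)-2,4-dihydroxybenzoyl]oxy}butanoate (O-TBS Hansforester J)
Conditions: NH4OAc, MeOH/H2O (4:1), rt
Reagents that add atoms: none
Why: Ammonium acetate-mediated methanolysis should cleave only the four aryl acetates, because phenoxide is a far better leaving group than a secondary alkoxide, so the three alkyl esters stay intact under these near-neutral conditions.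

Step 17
Reactants: 24 O-TBS Hansforester J
Product: 25 Hansforester J
Conditions: HF·pyridine, pyridine, THF, 0 °C → rt
Reagents that add atoms: none
Why: Fluoride-induced desilylation with pyridine-buffered HF should free the terminal secondary alcohol without base, so neither ester cleavage nor acyl migration is expected.

**Compound list**
1 | (S)-4-benzyl-3-propionyloxazolidin-2-one | CCC(=O)N1[C@@H](Cc2ccccc2)COC1=O | starting material
2 | 3,5-bis(benzyloxy)benzyl bromide | BrCc1cc(OCc2ccccc2)cc(OCc2ccccc2)c1 | starting material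
3 | sodium Z-enolate of 1 | C/C=C(\[O-])N1[C@@H](Cc2ccccc2)COC1=O.[Na+] | intermediate (not isolated)
4 | (S)-4-benzyl-3-[(R)-3-(3,5-bis(benzyloxy)phenyl)-2-methylpropanoyl]oxazolidin-2-one | C[C@H](Cc1cc(OCc2ccccc2)cc(OCc2ccccc2)c1)C(=O)N1[C@@H](Cc2ccccc2)COC1=O | intermediate
5 | (R)-3-[3,5-bis(benzyloxy)phenyl]-N-methoxy-N,2-dimethylpropanamide | C[C@H](Cc1cc(OCc2ccccc2)cc(OCc2ccccc2)c1)C(=O)N(C)OC | intermediate
6 | (R)-4-[3,5-bis(benzyloxy)phenyl]-3-methylbutan-2-one | C[C@H](Cc1cc(OCc2ccccc2)cc(OCc2ccccc2)c1)C(C)=O | intermediate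
7 | acetaldehyde | CC=O | starting material
8 | diisopinocampheylboron enolate of 6 | C=C(OB([C@H]1C[C@H]2C[C@@H]([C@@H]1C)C2(C)C)[C@H]1C[C@H]2C[C@@H]([C@@H]1C)C2(C)C)[C@H](C)Cc1cc(OCc2ccccc2)cc(OCc2ccccc2)c1 | intermediate (not isolated)
9 | (2R,5R)-1-[3,5-bis(benzyloxy)phenyl]-5-hydroxy-2-methylhexan-3-one | C[C@H](Cc1cc(OCc2ccccc2)cc(OCc2ccccc2)c1)C(=O)C[C@@H](C)O | intermediate
10 | aryl iminium chloride from 5 | C[C@H](Cc1cc(OCc2ccccc2)cc(OCc2ccccc2)c1C=[N+](C)C)C(=O)N(C)OC.[Cl-] | intermediate (not isolated)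
11 | (R)-3-[3,5-bis(benzyloxy)-2-formylphenyl]-N-methoxy-N,2-dimethylpropanamide | C[C@H](Cc1cc(OCc2ccccc2)cc(OCc2ccccc2)c1C=O)C(=O)N(C)OC | intermediate
12 | 2,4-bis(benzyloxy)-6-[(R)-3-[methoxy(methyl)amino]-2-methyl-3-oxopropyl]benzoic acid | C[C@H](Cc1cc(OCc2ccccc2)cc(OCc2ccccc2)c1C(=O)O)C(=O)N(C)OC | intermediate
13 | allyl 2,4-bis(benzyloxy)-6-[(R)-3-[methoxy(methyl)amino]-2-methyl-3-oxopropyl]benzoate | C[C@H](Cc1cc(OCc2ccccc2)cc(OCc2ccccc2)c1C(=O)OCC=C)C(=O)N(C)OC | intermediate
14 | allyl 2,4-bis(benzyloxy)-6-[(R)-2-methyl-3-oxobutyl]benzoate | C[C@H](Cc1cc(OCc2ccccc2)cc(OCc2ccccc2)c1C(=O)OCC=C)C(C)=O | intermediate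
15 | diisopinocampheylboron enolate of 14 | C=C(OB([C@H]1C[C@H]2C[C@@H]([C@@H]1C)C2(C)C)[C@H]1C[C@H]2C[C@@H]([C@@H]1C)C2(C)C)[C@H](C)Cc1cc(OCc2ccccc2)cc(OCc2ccccc2)c1C(=O)OCC=C | intermediate (not isolated)
16 | allyl 2,4-bis(benzyloxy)-6-[(2R,5R)-5-hydroxy-2-methyl-3-oxohexyl]benzoate | C[C@H](Cc1cc(OCc2ccccc2)cc(OCc2ccccc2)c1C(=O)OCC=C)C(=O)C[C@@H](C)O | intermediate
17 | allyl 2,4-bis(benzyloxy)-6-[(2R,5R)-5-(tert-butyldimethylsilyloxy)-2-methyl-3-oxohexyl]benzoate | C[C@H](Cc1cc(OCc2ccccc2)cc(OCc2ccccc2)c1C(=O)OCC=C)C(=O)C[C@@H](C)O[Si](C)(C)C(C)(C)C | intermediate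
18 | 2,4-bis(benzyloxy)-6-[(2R,5R)-5-(tert-butyldimethylsilyloxy)-2-methyl-3-oxohexyl]benzoic acid | C[C@H](Cc1cc(OCc2ccccc2)cc(OCc2ccccc2)c1C(=O)O)C(=O)C[C@@H](C)O[Si](C)(C)C(C)(C)C | intermediate
19 | 2,4-bis(benzyloxy)-6-[(2R,5R)-5-(tert-butyldimethylsilyloxy)-2-methyl-3-oxohexyl]benzoyl chloride | C[C@H](Cc1cc(OCc2ccccc2)cc(OCc2ccccc2)c1C(Cl)=O)C(=O)C[C@@H](C)O[Si](C)(C)C(C)(C)C | intermediate (not isolated)
20 | (2R,5R)-6-[3,5-bis(benzyloxy)phenyl]-5-methyl-4-oxohexan-2-yl 2,4-bis(benzyloxy)-6-[(2R,5R)-5-(tert-butyldimethylsilyloxy)-2-methyl-3-oxohexyl]benzoate | C[C@H](Cc1cc(OCc2ccccc2)cc(OCc2ccccc2)c1)C(=O)C[C@@H](C)OC(=O)c1c(OCc2ccccc2)cc(OCc2ccccc2)cc1C[C@@H](C)C(=O)C[C@@H](C)O[Si](C)(C)C(C)(C)C | intermediate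
21 | (2R,5R)-6-(3,5-dihydroxyphenyl)-5-methyl-4-oxohexan-2-yl 6-[(2R,5R)-5-(tert-butyldimethylsilyloxy)-2-methyl-3-oxohexyl]-2,4-dihydroxybenzoate | C[C@H](Cc1cc(O)cc(O)c1)C(=O)C[C@@H](C)OC(=O)c1c(O)cc(O)cc1C[C@@H](C)C(=O)C[C@@H](C)O[Si](C)(C)C(C)(C)C | intermediate
22 | tetra-O-acetyl O-TBS diketone (key-step precursor) | C[C@H](Cc1cc(OC(C)=O)cc(OC(C)=O)c1)C(=O)C[C@@H](C)OC(=O)c1c(OC(C)=O)cc(OC(C)=O)cc1C[C@@H](C)C(=O)C[C@@H](C)O[Si](C)(C)C(C)(C)C | intermediate
23 | tetra-O-acetyl O-TBS Hansforester J (key-step product) | C[C@H](Cc1cc(OC(C)=O)cc(OC(C)=O)c1)OC(=O)C[C@@H](C)OC(=O)c1c(OC(C)=O)cc(OC(C)=O)cc1C[C@@H](C)OC(=O)C[C@@H](C)O[Si](C)(C)C(C)(C)C | intermediate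
24 | O-TBS Hansforester J | C[C@H](Cc1cc(O)cc(O)c1)OC(=O)C[C@@H](C)OC(=O)c1c(O)cc(O)cc1C[C@@H](C)OC(=O)C[C@@H](C)O[Si](C)(C)C(C)(C)C | intermediate
25 | Hansforester J | C[C@H](Cc1cc(O)cc(O)c1)OC(=O)C[C@@H](C)OC(=O)c1c(O)cc(O)cc1C[C@@H](C)OC(=O)C[C@@H](C)O | target

**Step count**
Total: 17 steps. Longest linear sequence: 15 steps (steps 1, 2 and 5–17).

**Three steps most likely to fail**

1. Step 15 (key step). What may go wrong: the second oxygen insertion stalls, the β-aroyloxy ketone loses its aroyloxy group by elimination before it is oxidised, or migration of the CH2 group competes. The fallback is sequential oxygen insertion before the fragments are joined, so that each substrate holds one ketone and the milder mCPBA suffices. It sets out from 9 and 18. Alcohol 9 would be oxidised with mCPBA/NaHCO3 in CH2Cl2 (hydroxyl-assisted Baeyer–Villiger) to (R)-1-[3,5-bis(benzyloxy)phenyl]propan-2-yl (R)-3-hydroxybutanoate F1. Acid 18 would be oxidised with mCPBA in CH2Cl2/aqueous phosphate buffer to 2,4-bis(benzyloxy)-6-[(R)-2-{[(R)-3-(tert-butyldimethylsilyloxy)butanoyl]oxy}propyl]benzoic acid F2. F2 would be converted with 1-chloro-N,N,2-trimethylprop-1-en-1-amine into the corresponding benzoyl chloride F3 and coupled with F1 (pyridine, DMAP) to tetra-O-benzyl O-TBS Hansforester J F4. Hydrogenolysis of F4 (H2, Pd/C) would give 24, where the route is rejoined.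

2. Step 12. What may go wrong: slow acylation by the di-ortho-substituted aroyl chloride, with base-induced β-elimination of the aldol or of the product ester taking over. The fallback is a Mitsunobu esterification, in which the carboxylate of 18 is the nucleophile and the carbinol is inverted. It sets out from 6. Ketone 6 would be taken through the aldol of step 4 with (−)-Ipc2BCl, via the boron enolate of 6 bearing (−)-isopinocampheyl groups F5, to the epimeric alcohol (2R,5S)-1-[3,5-bis(benzyloxy)phenyl]-5-hydroxy-2-methylhexan-3-one F6. F6 and acid 18 with PPh3 and diisopropyl azodicarboxylate in toluene at 0 °C would give 20 with inversion at the carbinol, where the route is rejoined.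

3. Step 4 (step 9 carries the same risk). What may go wrong: poor facial selectivity in the addition to acetaldehyde, leaving a C5 epimer that is hard to separate. The fallback replaces the aldol by catalyst-controlled conjugate borylation of an enone. It sets out from 5. Weinreb amide 5 would be treated with LiCH2P(O)(OCH3)2 in THF at −78 °C to give dimethyl [(R)-4-(3,5-bis(benzyloxy)phenyl)-3-methyl-2-oxobutyl]phosphonate F7. A Horner–Wadsworth–Emmons reaction with acetaldehyde 7 (Ba(OH)2, THF/H2O) would give (R,E)-1-[3,5-bis(benzyloxy)phenyl]-2-methylhex-4-en-3-one F8. CuCl/NaOC(CH3)3 with a Josiphos-type chiral ferrocenyl bisphosphine (the enantiomer that leads to the (5R)-boronate), bis(pinacolato)diboron and MeOH would give (2R,5R)-1-[3,5-bis(benzyloxy)phenyl]-2-methyl-5-(4,4,5,5-tetramethyl-1,3,2-dioxaborolan-2-yl)hexan-3-one F9. Oxidation of F9 with NaBO3·4H2O in THF/H2O, with retention at carbon, would give 9, where the route is rejoined.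

Further compounds
F1 | step 15 | (R)-1-[3,5-bis(benzyloxy)phenyl]propan-2-yl (R)-3-hydroxybutanoate | C[C@H](Cc1cc(OCc2ccccc2)cc(OCc2ccccc2)c1)OC(=O)C[C@@H](C)O
F2 | step 15 | 2,4-bis(benzyloxy)-6-[(R)-2-{[(R)-3-(tert-butyldimethylsilyloxy)butanoyl]oxy}propyl]benzoic acid | C[C@H](Cc1cc(OCc2ccccc2)cc(OCc2ccccc2)c1C(=O)O)OC(=O)C[C@@H](C)O[Si](C)(C)C(C)(C)C
F3 | step 15 | 2,4-bis(benzyloxy)-6-[(R)-2-{[(R)-3-(tert-butyldimethylsilyloxy)butanoyl]oxy}propyl]benzoyl chloride | C[C@H](Cc1cc(OCc2ccccc2)cc(OCc2ccccc2)c1C(Cl)=O)OC(=O)C[C@@H](C)O[Si](C)(C)C(C)(C)C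
F4 | step 15 | tetra-O-benzyl O-TBS Hansforester J | C[C@H](Cc1cc(OCc2ccccc2)cc(OCc2ccccc2)c1)OC(=O)C[C@@H](C)OC(=O)c1c(OCc2ccccc2)cc(OCc2ccccc2)cc1C[C@@H](C)OC(=O)C[C@@H](C)O[Si](C)(C)C(C)(C)C
F5 | step 12 | boron enolate of 6 bearing (−)-isopinocampheyl groups | C=C(OB([C@@H]1C[C@@H]2C[C@H]([C@H]1C)C2(C)C)[C@@H]1C[C@@H]2C[C@H]([C@H]1C)C2(C)C)[C@H](C)Cc1cc(OCc2ccccc2)cc(OCc2ccccc2)c1
F6 | step 12 | (2R,5S)-1-[3,5-bis(benzyloxy)phenyl]-5-hydroxy-2-methylhexan-3-one | C[C@H](Cc1cc(OCc2ccccc2)cc(OCc2ccccc2)c1)C(=O)C[C@H](C)O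
F7 | step 4 | dimethyl [(R)-4-(3,5-bis(benzyloxy)phenyl)-3-methyl-2-oxobutyl]phosphonate | COP(=O)(CC(=O)[C@H](C)Cc1cc(OCc2ccccc2)cc(OCc2ccccc2)c1)OC
F8 | step 4 | (R,E)-1-[3,5-bis(benzyloxy)phenyl]-2-methylhex-4-en-3-one | C/C=C/C(=O)[C@H](C)Cc1cc(OCc2ccccc2)cc(OCc2ccccc2)c1
F9 | step 4 | (2R,5R)-1-[3,5-bis(benzyloxy)phenyl]-2-methyl-5-(4,4,5,5-tetramethyl-1,3,2-dioxaborolan-2-yl)hexan-3-one | C[C@H](Cc1cc(OCc2ccccc2)cc(OCc2ccccc2)c1)C(=O)C[C@@H](C)B1OC(C)(C)C(C)(C)O1
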